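**Retrosynthetic overview**

- The strategy rests on ring A (C4a, C5, C6, C7, C8, C8a): its three contiguous oxygens (C5–OH, C6–OMe, C7–O) and its one C–H (C8) correspond one-to-one to C1–C4 of a squarate-derived cyclobutenone attached to the pyranone carbon that becomes C8a.
- The two sulfate esters are taken back to hispidulin and its 7,4'-dibenzyl ether. Ring A is then opened at C4a–C5 to a 4-(4-oxopyran-2-yl)cyclobutenone (4π ring opening, 6π ring closure in the forward sense).
- That cyclobutenone is cut at the future C8–C8a bond by a Stille coupling. The electrophile is a 4-chlorocyclobutenone made from dimethyl squarate by reduction, exchange of the vinylogous methoxyl for benzyloxy, and chlorination.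
- The nucleophile is a 2-stannyl-6-aryl-4-pyranone made from 4-(benzyloxy)benzoyl chloride and 4,4-dichlorobut-3-en-2-one. Tin is put on only after the pyranone is closed, and it replaces a chlorine that sits next to the ring oxygen by construction.
- Ring order: aryl ring B is bought, pyranone ring C is closed first, ring A last.

Key step: step 7

Remark: the target is taken as the neutral bis(hydrogen sulfate) as drawn, released from its pyridinium salt on an H+ resin and kept cold; 4,4-dichlorobut-3-en-2-one is taken as a purchasable reagent; all cyclobutenone intermediates are racemic and the target is achiral.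

**Route**

Step 1
Reactants: 1 dimethyl squarate (3,4-dimethoxycyclobut-3-ene-1,2-dione)
Product: 2 4-hydroxy-2,3-dimethoxycyclobut-2-en-1-one (racemic)
Conditions: LiAlH(OtBu)3 (1.05 equiv), THF, −78 °C; cold aq. NH4Cl
Reagents that add atoms: none
Why: The bulky hydride LiAlH(OtBu)3 should add once to one of the two equivalent carbonyls of the squarate (chemoselective 1,2-reduction of a cyclobutenedione), and the new C4 stereocentre forms as a racemate that is erased in step 7.

Step 2
Reactants: 2 4-hydroxy-2,3-dimethoxycyclobut-2-en-1-one; 3 benzyl alcohol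
Product: 4 3-(benzyloxy)-4-hydroxy-2-methoxycyclobut-2-en-1-one (racemic)
Conditions: 3 (5 equiv), camphorsulfonic acid (5 mol %), CH2Cl2, 5 Å sieves, 25 °C
Reagents that add atoms: none
Why: Acid-catalysed vinylogous transesterification (addition–elimination at C3, the β-carbon of the enone) should exchange only the vinylogous-ester methoxyl, because the C2 methoxyl is an enol ether on the α-carbon and is not electrophilic, so the reduction in step 1 has already decided that OMe stays on C2 (future C6) and OBn goes to C3 (future C7); catalytic sulfonic acid is expected to be too weak to ionise the C4 hydroxyl, and no stereocentre is made.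

Step 3
Reactants: 4 3-(benzyloxy)-4-hydroxy-2-methoxycyclobut-2-en-1-one
Product: 5 3-(benzyloxy)-4-chloro-2-methoxycyclobut-2-en-1-one (racemic)
Conditions: SOCl2 (1.2 equiv), pyridine (1.5 equiv), CH2Cl2, −20 to 0 °C; filtered and concentrated cold, used at once
Reagents that add atoms: thionyl chloride, O=S(Cl)Cl
Why: Deoxychlorination of the secondary alcohol through its chlorosulfite should give the allylic chloride, and any chloride that returns at C2 of the alkoxy-stabilised allyl cation should revert to the conjugated 4-chloro isomer, which is kept away from water and alcohols because it ionises easily.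

Step 4
Reactants: 6 4-(benzyloxy)benzoyl chloride; 7 4,4-dichlorobut-3-en-2-one
Product: 9 2-[4-(benzyloxy)phenyl]-6-chloro-4H-pyran-4-one, via dichlorovinyl diketone 8 (not isolated)
Conditions: 7 (2 equiv), LiN(SiMe3)2 (2 equiv), THF, −78 °C; 6 (1 equiv), −78 to 0 °C; aq. NH4Cl; crude 8, K2CO3, MeCN, 50 °C
Reagents that add atoms: none
Why: Claisen-type C-acylation of the kinetic lithium enolate of the methyl ketone should give the 1,3-diketone, whose aryl-side enol oxygen then displaces one vinylic chloride by intramolecular addition–elimination (6-endo-trig closure of ring C), so the remaining chlorine is on the carbon next to the ring oxygen by construction.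

Step 5
Reactants: 9 2-[4-(benzyloxy)phenyl]-6-chloro-4H-pyran-4-one
Product: 10 2-[4-(benzyloxy)phenyl]-6-(tributylstannyl)-4H-pyran-4-one
Conditions: (Bu3Sn)2 (1.5 equiv), Pd(PPh3)4 (5 mol %), dioxane, 100 °C
Reagents that add atoms: hexabutylditin, CCCC[Sn](CCCC)(CCCC)[Sn](CCCC)(CCCC)CCCC
Why: Palladium-catalysed stannylation (oxidative addition of zerovalent palladium into the C–Cl bond of the vinylogous acid chloride, transmetalation with the ditin, reductive elimination) should install tin under neutral conditions, after the ring is complete, because a carbon–tin bond would not survive a protic pyranone-forming cyclisation.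

Step 6
Reactants: 10 2-[4-(benzyloxy)phenyl]-6-(tributylstannyl)-4H-pyran-4-one; 5 3-(benzyloxy)-4-chloro-2-methoxycyclobut-2-en-1-one
Product: 11 3-(benzyloxy)-4-{6-[4-(benzyloxy)phenyl]-4-oxo-4H-pyran-2-yl}-2-methoxycyclobut-2-en-1-one (racemic)
Conditions: Pd2(dba)3 (2.5 mol %), P(2-furyl)3 (10 mol %), dioxane, 45 °C
Reagents that add atoms: none
Why: Stille coupling of a 4-chlorocyclobutenone with an alkenylstannane: zerovalent palladium should insert into the allylic C4–Cl bond, the pyranyl group is transferred from tin, and reductive elimination at C4 (the unsubstituted allyl terminus, which keeps the conjugated vinylogous ester) should give 11 as a racemate below the temperature at which it ring-opens.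

Step 7
Reactants: 11 3-(benzyloxy)-4-{6-[4-(benzyloxy)phenyl]-4-oxo-4H-pyran-2-yl}-2-methoxycyclobut-2-en-1-one
Product: 14 7-(benzyloxy)-2-[4-(benzyloxy)phenyl]-5-hydroxy-6-methoxy-4H-chromen-4-one (7,4'-di-O-benzylhispidulin), via dienylketene 12 (not isolated), via dienone 13 (not isolated)
Conditions: PhMe (0.02 M), degassed, 105 °C
Reagents that add atoms: none
Why: Heating should open the cyclobutenone by conrotatory 4π electrocyclic cleavage of the C1–C4 bond to a vinylketene; the opening is reversible, so although the pyranyl group prefers to turn outward, material drains through the inward-rotated isomer 12, the only one whose ketene carbon can reach the pyranone. A thermal disrotatory 6π electrocyclisation over the ketene C=C, the C3=C4 alkene and the pyranone C2=C3 bond then joins the ketene carbon to pyranone C3 (the nucleophilic α-carbon of the vinylogous ester), forming C4a–C5 and closing the six-membered ring A as dienone 13, which should enolise at once to phenol 14. The closest known reaction type is the thermal ring expansion of 4-aryl-, 4-heteroaryl- and 4-alkenylcyclobutenones to phenols and benzo-fused heterocycles, here run on the alkene of a 4-pyranone. The stereocentres of 11 and 13 are erased on aromatisation, so no stereocontrol is needed. The step needs ring closure to outrun ketene dimerisation and capture by nucleophiles, which dilution in dry degassed toluene should secure, and its regiochemistry is fixed by connectivity: the ketene carbon can bond only to C4a, so the former carbonyl becomes the chelated 5-OH and the squarate oxygens arrive as 6-OMe and 7-OBn.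

Step 8
Reactants: 14 7,4'-di-O-benzylhispidulin
Product: 15 hispidulin (5,7-dihydroxy-2-(4-hydroxyphenyl)-6-methoxy-4H-chromen-4-one)
Conditions: H2 (1 atm), 10% Pd/C, THF–MeOH, 25 °C
Reagents that add atoms: none
Why: Catalytic hydrogenolysis should cleave both benzyl aryl ethers faster than it reduces the flavone C2=C3 bond, leaving the methyl ether untouched.

Step 9
Reactants: 15 hispidulin
Product: 17 hispidulin 7,4'-disulfate (5-hydroxy-6-methoxy-4-oxo-2-[4-(sulfooxy)phenyl]-4H-chromen-7-yl hydrogen sulfate), via bis(pyridinium) disulfate 16 (not isolated)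
Conditions: SO3·pyridine (6 equiv), pyridine, 25 to 45 °C; H2O, Dowex 50W (H+ form), 0 °C; freeze-drying
Reagents that add atoms: sulfur trioxide–pyridine complex, O=S(=O)([O-])[n+]1ccccc1
Why: O-Sulfonation of phenols by SO3·pyridine should take the free 7- and 4'-hydroxyls, while the 5-hydroxyl, hydrogen-bonded to the C4 carbonyl and flanked by the 6-methoxyl, stays unreacted, and cold cation exchange releases the diacid.

**Compound list**

1 | dimethyl squarate (3,4-dimethoxycyclobut-3-ene-1,2-dione) | COC1=C(OC)C(=O)C1=O | starting material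
2 | 4-hydroxy-2,3-dimethoxycyclobut-2-en-1-one (racemic) | O=C1C(OC)=C(OC)C1O | intermediate
3 | benzyl alcohol | OCc1ccccc1 | starting material
4 | 3-(benzyloxy)-4-hydroxy-2-methoxycyclobut-2-en-1-one (racemic) | O=C1C(OC)=C(OCc2ccccc2)C1O | intermediate
5 | 3-(benzyloxy)-4-chloro-2-methoxycyclobut-2-en-1-one (racemic) | O=C1C(OC)=C(OCc2ccccc2)C1Cl | intermediate
6 | 4-(benzyloxy)benzoyl chloride | O=C(Cl)c1ccc(OCc2ccccc2)cc1 | starting material
7 | 4,4-dichlorobut-3-en-2-one | CC(=O)C=C(Cl)Cl | starting material
8 | 1-[4-(benzyloxy)phenyl]-5,5-dichloropent-4-ene-1,3-dione | O=C(CC(=O)C=C(Cl)Cl)c1ccc(OCc2ccccc2)cc1 | intermediate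
9 | 2-[4-(benzyloxy)phenyl]-6-chloro-4H-pyran-4-one | O=c1cc(Cl)oc(-c2ccc(OCc3ccccc3)cc2)c1 | intermediate
10 | 2-[4-(benzyloxy)phenyl]-6-(tributylstannyl)-4H-pyran-4-one | CCCC[Sn](CCCC)(CCCC)c1cc(=O)cc(-c2ccc(OCc3ccccc3)cc2)o1 | intermediate
11 | 3-(benzyloxy)-4-{6-[4-(benzyloxy)phenyl]-4-oxo-4H-pyran-2-yl}-2-methoxycyclobut-2-en-1-one (racemic) | O=C1C(OC)=C(OCc2ccccc2)C1c1cc(=O)cc(-c2ccc(OCc3ccccc3)cc2)o1 | intermediate
12 | (3E)-3-(benzyloxy)-4-{6-[4-(benzyloxy)phenyl]-4-oxo-4H-pyran-2-yl}-2-methoxybuta-1,3-dien-1-one (pyranyl cis to the ketene-bearing carbon) | O=C=C(OC)/C(OCc1ccccc1)=C\c1cc(=O)cc(-c2ccc(OCc3ccccc3)cc2)o1 | intermediate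
13 | 7-(benzyloxy)-2-[4-(benzyloxy)phenyl]-6-methoxy-4aH-chromene-4,5-dione (racemic) | O=C1C(OC)=C(OCc2ccccc2)C=C2OC(-c3ccc(OCc4ccccc4)cc3)=CC(=O)C12 | intermediate
14 | 7-(benzyloxy)-2-[4-(benzyloxy)phenyl]-5-hydroxy-6-methoxy-4H-chromen-4-one (7,4'-di-O-benzylhispidulin) | COc1c(OCc2ccccc2)cc2oc(-c3ccc(OCc4ccccc4)cc3)cc(=O)c2c1O | intermediate
15 | hispidulin | COc1c(O)cc2oc(-c3ccc(O)cc3)cc(=O)c2c1O | intermediate
16 | bis(pyridinium) salt of hispidulin 7,4'-disulfate | COc1c(OS(=O)(=O)[O-])cc2oc(-c3ccc(OS(=O)(=O)[O-])cc3)cc(=O)c2c1O.c1cc[nH+]cc1.c1cc[nH+]cc1 | intermediate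
17 | hispidulin 7,4'-disulfate | COc1c(OS(=O)(=O)O)cc2oc(-c3ccc(OS(=O)(=O)O)cc3)cc(=O)c2c1O | target

**Step count**

Total: 9 steps. Longest linear sequence: 7 steps (steps 1, 2, 3, 6, 7, 8, 9).

**Steps most likely to fail**

Step 7. The dienylketene may be lost to dimerisation or to capture by traces of nucleophile, or the cyclobutenone may decompose during repeated unproductive opening and reclosure before the inward-rotated isomer closes onto the electron-poor pyranone alkene. The fallback gives up the electrocyclisation, brings ring A in ready-made and closes ring C last; it sets out from acid chloride 6 and rejoins the route at hispidulin 15. Commercial 1-[2,4-bis(benzyloxy)-6-hydroxyphenyl]ethan-1-one F1 would undergo Elbs persulfate oxidation (K2S2O8, aq. NaOH) para to the free phenol to give potassium 3-acetyl-2,6-bis(benzyloxy)-4-hydroxyphenyl sulfate F2, hydrolysed with warm dilute HCl to 1-[2,4-bis(benzyloxy)-3,6-dihydroxyphenyl]ethan-1-one F3. The non-chelated hydroxyl would be methylated (Me2SO4, K2CO3, acetone) to 1-[2,4-bis(benzyloxy)-6-hydroxy-3-methoxyphenyl]ethan-1-one F4. Acylation with 6 in pyridine should give 2-acetyl-3,5-bis(benzyloxy)-4-methoxyphenyl 4-(benzyloxy)benzoate F5, and the Baker–Venkataraman rearrangement (KOH, pyridine, 50 °C) should give 1-[2,4-bis(benzyloxy)-6-hydroxy-3-methoxyphenyl]-3-[4-(benzyloxy)phenyl]propane-1,3-dione F6. Cyclodehydration (cat. H2SO4, AcOH) would close 5,7-bis(benzyloxy)-2-[4-(benzyloxy)phenyl]-6-methoxy-4H-chromen-4-one F7, the single free ortho-hydroxyl of F6 fixing the 6-methoxy pattern. Hydrogenolysis (H2, 10% Pd/C) would then give 15, which enters step 9.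

Step 6. Transfer of the electron-poor pyranyl group from tin to palladium may be slow, so that chloride 5 is lost by ionisation or thermal ring opening first; the coupled product may also ring-expand prematurely at the coupling temperature. The fallback replaces tin by zinc so that the coupling runs at room temperature; it sets out from chloropyranone 9 and rejoins at 11. Finkelstein-type exchange on the vinylogous acid chloride (NaI, MeCN, 60 °C) should give 2-[4-(benzyloxy)phenyl]-6-iodo-4H-pyran-4-one F8. Zinc insertion (Zn dust, LiCl, THF, 25 °C) would give {6-[4-(benzyloxy)phenyl]-4-oxo-4H-pyran-2-yl}zinc iodide F9. A Negishi coupling of F9 with 5 (Pd2(dba)3, P(2-furyl)3, THF, 25 °C) should then deliver 11.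

Step 2. Under acid the C4 hydroxyl may ionise to the allyl cation stabilised by the C2 methoxyl, which leads to loss of the vinylogous ester or to etherification at C4; the exchange may also stop short of completion. The fallback masks the hydroxyl and runs the exchange under base; it sets out from 2 and rejoins at 4. Silylation (TBSCl, imidazole, DMF) should give 4-[(tert-butyldimethylsilyl)oxy]-2,3-dimethoxycyclobut-2-en-1-one F10. Addition–elimination of benzyl alkoxide at C3 (benzyl alcohol 3, cat. NaH, THF, 0 °C) should give 3-(benzyloxy)-4-[(tert-butyldimethylsilyl)oxy]-2-methoxycyclobut-2-en-1-one F11. Desilylation (HF·pyridine, THF, 0 °C) would then release 4.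

**Further compounds**

F1 | step 7 | 1-[2,4-bis(benzyloxy)-6-hydroxyphenyl]ethan-1-one | CC(=O)c1c(O)cc(OCc2ccccc2)cc1OCc1ccccc1
F2 | step 7 | potassium 3-acetyl-2,6-bis(benzyloxy)-4-hydroxyphenyl sulfate | CC(=O)c1c(O)cc(OCc2ccccc2)c(OS(=O)(=O)[O-])c1OCc1ccccc1.[K+]
F3 | step 7 | 1-[2,4-bis(benzyloxy)-3,6-dihydroxyphenyl]ethan-1-one | CC(=O)c1c(O)cc(OCc2ccccc2)c(O)c1OCc1ccccc1
F4 | step 7 | 1-[2,4-bis(benzyloxy)-6-hydroxy-3-methoxyphenyl]ethan-1-one | CC(=O)c1c(O)cc(OCc2ccccc2)c(OC)c1OCc1ccccc1
F5 | step 7 | 2-acetyl-3,5-bis(benzyloxy)-4-methoxyphenyl 4-(benzyloxy)benzoate | CC(=O)c1c(OC(=O)c2ccc(OCc3ccccc3)cc2)cc(OCc2ccccc2)c(OC)c1OCc1ccccc1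
F6 | step 7 | 1-[2,4-bis(benzyloxy)-6-hydroxy-3-methoxyphenyl]-3-[4-(benzyloxy)phenyl]propane-1,3-dione | O=C(CC(=O)c1c(O)cc(OCc2ccccc2)c(OC)c1OCc1ccccc1)c1ccc(OCc2ccccc2)cc1
F7 | step 7 | 5,7-bis(benzyloxy)-2-[4-(benzyloxy)phenyl]-6-methoxy-4H-chromen-4-one | COc1c(OCc2ccccc2)cc2oc(-c3ccc(OCc4ccccc4)cc3)cc(=O)c2c1OCc1ccccc1
F8 | step 6 | 2-[4-(benzyloxy)phenyl]-6-iodo-4H-pyran-4-one | O=c1cc(I)oc(-c2ccc(OCc3ccccc3)cc2)c1
F9 | step 6 | {6-[4-(benzyloxy)phenyl]-4-oxo-4H-pyran-2-yl}zinc iodide | O=c1cc([Zn]I)oc(-c2ccc(OCc3ccccc3)cc2)c1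
F10 | step 2 | 4-[(tert-butyldimethylsilyl)oxy]-2,3-dimethoxycyclobut-2-en-1-one | CC(C)(C)[Si](C)(C)OC1C(=O)C(OC)=C1OC
F11 | step 2 | 3-(benzyloxy)-4-[(tert-butyldimethylsilyl)oxy]-2-methoxycyclobut-2-en-1-one | CC(C)(C)[Si](C)(C)OC1C(=O)C(OC)=C1OCc1ccccc1
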